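**Assumption:** 2,3-dibromoanisole (1) is taken as a purchasable compound, and formaldehyde (2) is charged as paraformaldehyde, which depolymerises in acid. Locants used throughout: in each ring C1 bears the bridging carbon C7, C2 and C3 bear bromine, C4 and C5 bear oxygen, and C6 is CH.

## Structural features

- The target 7 is a symmetric diarylmethane: two identical benzene rings (ring A and ring B) joined through one sp3 carbon, C7, which is bonded to C1 of each ring.
- Each ring is pentasubstituted: C7 on C1, bromine on C2 and C3, hydroxyl on C4 and C5, and a single ring hydrogen on C6.
- There is no stereocentre, and the two halves are equivalent, so every operation can be run in two directions at once.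
- The fragile groups are the two catechols and the four aryl C–Br bonds. The catechols are oxidised easily, above all in base, to ortho-quinones that can enolise through the doubly benzylic C7–H bonds to quinone methides. The C–Br bonds exclude hydrogenolysis, dissolving metals, organolithium reagents and most zerovalent-metal catalysis.
- The real difficulty is regiochemical. Two adjacent bromines must sit between the bridge and the catechol on both rings. Electrophilic bromination of a preformed bis-catechol would have three CH positions per ring to choose from and no reliable way to stop at the 2,3-pattern.
- The plan therefore buys the bromines in place and moves the late regiochemical decision to oxygen. At the mono-phenol stage the C4 hydroxyl has C3 (bromine) and C5 (hydrogen) as its ortho carbons and C1 (bearing C7) as its para carbon. C5 is then the only ring carbon at which an oxygen delivered from the C4 oxygen can land without displacing a substituent.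

## Logic of the disconnections

**7 to 6.** The last retrosynthetic move changes only the oxidation level: the four O–H bonds of 7 are removed to give 6. No skeletal bond is cut. The move is made because 6, not 7, is what an oxygen-transfer reagent actually releases from a phenol. The forward demand is a reduction that is faster than enolisation of 6 through C7–H and that leaves C–Br untouched, so a mild two-electron reductant has to be added to the same flask.

**6 to 5.** The C5–O bonds of both rings are cut. This removes one oxygen per ring and leaves a phenol with an ordinary 1,2,3,4-tetrasubstituted ring, which is far easier to assemble than the pentasubstituted catechol. The forward step must oxygenate an electron-poor phenol twice, specifically ortho to the hydroxyl. One equivalent of oxidant per ring is enough, because the iodine reagent passes from the pentavalent to the monovalent state.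

**5 to 4.** The two phenolic O–H bonds are replaced by O–CH3 bonds. A free phenol would take a one-carbon electrophile at C6 as well as at C4 and would go on to oligomers, whereas an aryl methyl ether is a dependable para director. The gain is positional control in the next disconnection, at the price of one step. The forward demand is an ether cleavage that spares the C–Br bonds and the C1–C7 bonds.

**4 to 1 and 2 (through 3).** The C1–C7 bonds of both rings are cut. The first cut gives 3 and 1, and the second returns 3 to 1 and 2. C7 is at the oxidation level of formaldehyde, and C1 lies para to the ring oxygen, so both bonds can come from one acid-mediated condensation. The target is thereby reduced to two copies of a commercial arene that already holds both bromines in the correct relationship. The forward step must substitute 1 at C4 (next to bromine) and not at C6, and must stop after two arylations.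

## Other disconnections considered

**Alternative 1:** Each benzene ring is taken apart at C5–C6, C1–C2 and C4–C5.
- Cut: this leaves 1,4-pentadiyne A1, which supplies C6, C1, C7, C1' and C6', and two molecules of the vinylketene 2,3-dibromo-4-methoxybuta-1,3-dien-1-one A2 (Z isomer drawn; either geometry would serve), each supplying C5, C2, C3 and C4 of one ring.
- Forward key step: a double Danheiser benzannulation. The ketene C=C bond of A2 adds [2+2] to each terminal alkyne of A1. Four-electron opening of the vinylcyclobutenone, six-electron closure of the dienylketene and enolisation would give bis(2,3-dibromo-5-hydroxy-4-methoxyphenyl)methane A3. Cleavage of the two methyl ethers of A3 would then give 7.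
- In favour: every substituent is placed by the connectivity of the fragments, so no aromatic substitution has to be steered. The catechol oxygens arrive at the final oxidation level, so no quinone and no quinone methide hazard arises. On that point it is better than the chosen plan.
- Against: unactivated terminal alkynes are weak partners for ketenes. A1 is volatile, hazardous and isomerises to conjugated and allenic isomers under the basic conditions usually used to release a ketene. A2 is an alpha-bromo ketene carrying a vinyl bromide and an enol ether; it would need a multistep precursor and should dimerise readily. The annulation must also succeed twice on one molecule.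
- Comparison: on structure it is the more convergent plan and equal in regiochemical certainty. On mechanism it needs a cycloaddition and two electrocyclic events per ring, against a single oxygen transfer. On step economy it is clearly longer than three operations, since precursor synthesis, annulation and ether cleavage all count.

**Alternative 2:** Each ring is cut at C1–C2 and C3–C4.
- Cut: this gives the bis-pyrone 6,6'-methylenebis(3,4-dimethoxy-2H-pyran-2-one) A4 and two molecules of bis(trimethylsilyl)acetylene A5.
- Forward key step: each pyrone ring of A4 undergoes Diels–Alder addition of A5 across pyrone C3 and C6, followed by decarboxylative cycloreversion, to give bis[4,5-dimethoxy-2,3-bis(trimethylsilyl)phenyl]methane A6. Four ipso bromodesilylations and four ether cleavages would then lead to 7.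
- In favour: the pyrone cycloaddition and decarboxylation sequence is a well-established arene synthesis. The silyl groups mark C2 and C3 for site-specific halogenation independent of directing effects. Neither a quinone nor a Friedel–Crafts step is involved, which is an advantage over the chosen plan.
- Against: A5 is a hindered, electronically neutral dienophile, and the dimethoxypyrone rings of A4 are electron-rich dienes, so the pairing is poorly matched and would call for forcing temperatures. Four crowded aryl–silicon bonds must be turned into C–Br bonds without protodesilylation, while the electron-rich ring still offers C6–H to the electrophile. Four methyl ethers remain to be cleaved.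
- Comparison: on structure its certainty at C2 and C3 only equals that of the chosen plan, which buys the bromines in place. On mechanism it adds eight functional-group exchanges after the ring synthesis. On step economy it is much the weaker, since A4 itself needs a multistep preparation.

**Alternative 3:** Each ring is cut at C3–C4 and C5–C6.
- Cut: this gives the bis-sulfone 4,4'-methylenebis(2,3-dibromothiophene 1,1-dioxide) A7 and two molecules of di-tert-butoxyethyne A8.
- Forward key step: A8 adds across the two alpha carbons of each sulfone ring of A7 in an inverse-demand Diels–Alder reaction. Cheletropic loss of the sulfone bridge would give bis(2,3-dibromo-4,5-di-tert-butoxyphenyl)methane A9. Acidolysis of the four tert-butyl ethers would give 7.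
- In favour: the electron-poor diene and the electron-rich ynediether are well matched, and the bromines are already in place. The final deprotection needs only mild protic acid, which is gentler than step 2 of the chosen plan and a point on which this alternative is better. It also avoids any quinone.
- Against: thiophene dioxides with an unsubstituted alpha carbon dimerise readily. Oxidising an electron-poor dibromothiophene to the dioxide needs very strong oxygen-transfer agents. A8 loses its tert-butyl groups on mild heating, so the thermal window for cycloaddition and extrusion is narrow. A7 requires a multistep synthesis with a bromination-pattern problem of its own.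
- Comparison: on structure it matches the chosen plan in carrying the halogens from the start. On mechanism it replaces one directed oxygen transfer by a cycloaddition and extrusion on two fragile partners. On step economy it is clearly longer.

Key step: step 3

## Route

Step 1
Reactants: 1 2,3-dibromoanisole (1,2-dibromo-3-methoxybenzene); 2 formaldehyde (charged as paraformaldehyde)
Product: 4 bis(2,3-dibromo-4-methoxyphenyl)methane, via benzylic alcohol 3 (not isolated)
Conditions: 1 (2.5 equiv), (CH2O)n (1 equiv), conc. H2SO4, AcOH, 50 °C
Reagents that add atoms: none
Why: Acid-mediated hydroxyalkylation followed by Friedel–Crafts benzylation (Baeyer-type diarylmethane condensation): protonated formaldehyde attacks 1 at C4, para to the methoxy group, the site that 2,3-dihaloanisoles generally offer to Friedel–Crafts electrophiles, and alcohol 3 ionises to a methoxy-stabilised benzyl cation that alkylates a second molecule of 1 at the same carbon. The excess of 1 should keep the less reactive ortho positions of 4 from being alkylated further.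

Step 2
Reactants: 4 bis(2,3-dibromo-4-methoxyphenyl)methane
Product: 5 4,4'-methylenebis(2,3-dibromophenol)
Conditions: BBr3 (3 equiv), CH2Cl2, −78 °C → rt; then H2O
Reagents that add atoms: none
Why: Lewis-acid cleavage of aryl methyl ethers: each ether oxygen coordinates to boron, bromide attacks the methyl carbon in an SN2 step, and hydrolysis of the aryloxyborane frees the phenol. Aryl bromides and the diarylmethane bridge should be inert to BBr3 at or below room temperature.

Step 3
Reactants: 5 4,4'-methylenebis(2,3-dibromophenol)
Product: 7 bis(2,3-dibromo-4,5-dihydroxyphenyl)methane, via bis-ortho-quinone 6 (not isolated)
Conditions: IBX (2.2 equiv), DMF, rt (to 40 °C if slow), N2, dark; then aq Na2S2O4, 0 °C → rt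
Reagents that add atoms: 2-iodoxybenzoic acid (IBX), O=C1OI(=O)(O)c2ccccc12
Why: IBX ortho-oxygenation of a phenol with reduction in the same flask: each phenol oxygen of 5 first exchanges onto the pentavalent iodine of IBX with loss of water. Within that aryloxy-iodane an oxo ligand is passed intramolecularly to the ortho carbon C5 in a [2,3]-type shift, which makes the C5–O bond and lowers iodine to the trivalent state. Tautomerisation gives a catechol still bound to trivalent iodine, and its collapse to 2-iodobenzoic acid (monovalent iodine) releases the ortho-quinone; on both rings this gives 6, with two C–O bonds as the only skeletal change, no ring closed and no stereocentre formed. The closest known reaction type is the regioselective IBX oxidation of para-substituted phenols to ortho-quinones with reductive work-up to catechols. The selectivity required is oxygen transfer to C5 rather than ipso to bromine at C3, and attack on the ring rather than on the C7 methylene; it is secured because C1 (para) carries C7, C3 is blocked by a bulky and electron-poor C–Br unit, C5 is the only unsubstituted ortho carbon within reach of the tethered oxo ligand, and benzylic oxidation by IBX needs far higher temperatures. The two bromines make the phenol a weaker ligand and nucleophile, so gentle warming may be needed, but only as far as 6 tolerates. Na2S2O4 added directly should then reduce each quinone ring by two electrons and two protons to the catechol, faster than enolisation through C7–H to a quinone methide or displacement of bromide can occur, and it also destroys surplus oxidant.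

## Compound list

1 | 2,3-dibromoanisole (1,2-dibromo-3-methoxybenzene) | COc1cccc(Br)c1Br | starting material
2 | formaldehyde (charged as paraformaldehyde) | C=O | starting material
3 | (2,3-dibromo-4-methoxyphenyl)methanol | COc1ccc(CO)c(Br)c1Br | intermediate
4 | bis(2,3-dibromo-4-methoxyphenyl)methane | COc1ccc(Cc2ccc(OC)c(Br)c2Br)c(Br)c1Br | intermediate
5 | 4,4'-methylenebis(2,3-dibromophenol) | Oc1ccc(Cc2ccc(O)c(Br)c2Br)c(Br)c1Br | intermediate
6 | 5,5'-methylenebis(3,4-dibromocyclohexa-3,5-diene-1,2-dione) | O=C1C=C(CC2=CC(=O)C(=O)C(Br)=C2Br)C(Br)=C(Br)C1=O | intermediate
7 | bis(2,3-dibromo-4,5-dihydroxyphenyl)methane | Oc1cc(Cc2cc(O)c(O)c(Br)c2Br)c(Br)c(Br)c1O | target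

## Step count and least certain steps

Total step count: 3. Longest linear sequence: 3 steps (1 → 4 → 5 → 7). The route is linear, and two molecules of 1 enter in step 1.

**Step 3 (key step).** Three processes threaten it.
- The ligand exchange and oxygen transfer may be slow, because two bromines lower the electron density of each phenol. Forcing the reaction with heat gives time for the second process.
- The quinone rings of 6 may enolise through the C7–H bonds to a quinone methide, which then takes up water or 2-iodobenzoate at C7.
- Nucleophiles may add and eliminate bromide at the bromine-bearing C2 and C3 of the quinone, or oxygen may be transferred ipso to bromine at C3. Either would cost a bromine.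

Fallback, setting out from 5 and returning at 7: the C5 oxygen is installed without ever reaching the quinone level. Magnesium-phenoxide-directed ortho-formylation of 5 (MgCl2, Et3N, paraformaldehyde, MeCN, reflux) should place a formyl group on C5 of each ring, the only free ortho carbon, to give 5,5'-methylenebis(3,4-dibromo-2-hydroxybenzaldehyde) F1. Dakin oxidation of F1 (H2O2, aqueous NaOH, 0 °C, under nitrogen, with prompt acidification) should convert each formyl group through the aryl formate into a hydroxyl and deliver 7. This costs one step more.

**Step 1.** Positional control may be lost through attack at C6, ortho to the methoxy group, instead of at C4. Alkylation may also continue at the ortho positions of 4 to give oligomers. Both become more likely if the deactivated ring makes the first hydroxymethylation slow relative to capture of the benzyl cation by product.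

Fallback, setting out from 1 and returning at 4, with 3 as an isolated compound on the way: the two C–C bonds are formed in separate operations. Rieche formylation of 1 (Cl2CHOMe, TiCl4, CH2Cl2, 0 °C) should give 2,3-dibromo-4-methoxybenzaldehyde F2, which can be freed of any ortho isomer at the single-ring stage. Reduction of F2 with NaBH4 in MeOH gives 3. Alcohol 3 is then used as the limiting electrophile in a Friedel–Crafts benzylation of a second, excess portion of 1 (catalytic TfOH, CH2Cl2) to give 4.

**Step 2.** Cleavage may be incomplete if a partly reacted aryloxyborane precipitates. A C1–C7 bond may also be broken by ipso protonation para to oxygen by the HBr that forms.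

Fallback, setting out from 1 and returning at 5: the ether is cleaved before the bridge exists. BBr3 on 1 gives 2,3-dibromophenol F3, which can also be purchased. Condensation of excess F3 with 2 in aqueous H2SO4 gives 5 directly. The price is the weaker para control of a free phenol, so ortho-linked isomers would have to be removed by crystallisation.

## Further compounds

F1 | step 3 | 5,5'-methylenebis(3,4-dibromo-2-hydroxybenzaldehyde) | O=Cc1cc(Cc2cc(C=O)c(O)c(Br)c2Br)c(Br)c(Br)c1O
F2 | step 1 | 2,3-dibromo-4-methoxybenzaldehyde | COc1ccc(C=O)c(Br)c1Br
F3 | step 2 | 2,3-dibromophenol | Oc1cccc(Br)c1Br
A1 | alternative 1 | 1,4-pentadiyne | C#CCC#C
A2 | alternative 1 | (Z)-2,3-dibromo-4-methoxybuta-1,3-dien-1-one | O=C=C(Br)/C(Br)=C/OC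
A3 | alternative 1 | bis(2,3-dibromo-5-hydroxy-4-methoxyphenyl)methane | COc1c(O)cc(Cc2cc(O)c(OC)c(Br)c2Br)c(Br)c1Br
A4 | alternative 2 | 6,6'-methylenebis(3,4-dimethoxy-2H-pyran-2-one) | COC1=C(OC)C(=O)OC(CC2=CC(OC)=C(OC)C(=O)O2)=C1
A5 | alternative 2 | bis(trimethylsilyl)acetylene | C[Si](C)(C)C#C[Si](C)(C)C
A6 | alternative 2 | bis[4,5-dimethoxy-2,3-bis(trimethylsilyl)phenyl]methane | COc1cc(Cc2cc(OC)c(OC)c([Si](C)(C)C)c2[Si](C)(C)C)c([Si](C)(C)C)c([Si](C)(C)C)c1OC
A7 | alternative 3 | 4,4'-methylenebis(2,3-dibromothiophene 1,1-dioxide) | O=S1(=O)C=C(CC2=CS(=O)(=O)C(Br)=C2Br)C(Br)=C1Br
A8 | alternative 3 | di-tert-butoxyethyne | CC(C)(C)OC#COC(C)(C)C
A9 | alternative 3 | bis(2,3-dibromo-4,5-di-tert-butoxyphenyl)methane | CC(C)(C)Oc1cc(Cc2cc(OC(C)(C)C)c(OC(C)(C)C)c(Br)c2Br)c(Br)c(Br)c1OC(C)(C)C
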